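**Plan**

- Retrosynthesis: the seven phenol acetals come off last. The ring bond between the ketone α-carbon and the ring carbon bearing the chalcone aryl group is then cut by a retro-1,3-shift, which contracts the cyclohexene to a 2-aroyl-1-methyl-1-styrylcyclobutane.
- Enabling feature: in the cyclohexene the aroyl-bearing carbon is bonded to an allylic ring carbon that is also benzylic to the 2,6-dioxygenated arene, and the ring C=C carries the methyl group at its far end. An enolate at the first atom and an allyl cation over the other three are therefore both stabilised, and the same pair is reachable from the strained cyclobutane in which the enolate carbon is still bonded to the methyl-bearing carbon.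
- Further cuts on the cyclobutane: styryl C–aryl (Heck), aryl–C(=O) (aryllithium plus N-methoxy-N-methylamide), benzylic C–aryl (rhodium-catalysed conjugate arylation) and ring C–C(=O) (carbonylation of an enol triflate). This leads back to 2-methyl-2-vinylcyclobutanone, itself made by enlarging a cyclopropane.
- Forward order of rings: cyclopropane, cyclobutanone, cyclobutene, cyclobutane that receives the three arenes one after the other, cyclohexene by two-carbon ring expansion, deprotection.
- Stereochemistry: the benzylic carbon bearing the 2,4-dioxygenated phenyl group is set by the chiral ligand in the conjugate arylation. The other two centres are set relative to it in the ring expansion (reversible closure, all-trans product). The quaternary cyclobutane carbon is carried as both epimers because it becomes sp2.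

Key step: step 15

Remark: the antipode of the chiral diene ligand used in the conjugate arylation is to be fixed by a test reaction so that the aryl-bearing carbon has the configuration drawn; the quaternary cyclobutane carbon is carried as a mixture of both epimers.

**Route**

Step 1
Reactants: 1 cyclopropyl phenyl sulfide; 2 methyl vinyl ketone (but-3-en-2-one)
Product: 4 2-[1-(phenylsulfanyl)cyclopropyl]but-3-en-2-ol (racemic), via 1-lithiocyclopropyl phenyl sulfide 3 (not isolated)
Conditions: n-BuLi, THF, 0 °C; then 2, −78 °C; H2O quench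
Reagents that add atoms: none
Why: Sulfur-assisted α-lithiation of the cyclopropane followed by 1,2-addition of the organolithium to the enone carbonyl at low temperature gives the tertiary allylic cyclopropylcarbinol (organolithium carbonyl addition).

Step 2
Reactants: 4 2-[1-(phenylsulfanyl)cyclopropyl]but-3-en-2-ol
Product: 5 2-methyl-2-vinylcyclobutan-1-one (racemic)
Conditions: HBF4 (48 % aq), Et2O, 0 °C to rt
Reagents that add atoms: water, O
Why: Acid ionises the tertiary allylic carbinol, the cyclopropylcarbinyl cation enlarges to the sulfur-stabilised cyclobutyl cation and hydrolysis of this thionium ion releases the cyclobutanone (cyclopropylcarbinyl-to-cyclobutyl rearrangement, the secosulfenylation route to 2,2-disubstituted cyclobutanones).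

Step 3
Reactants: 5 2-methyl-2-vinylcyclobutan-1-one
Product: 7 4-methyl-4-vinylcyclobut-1-en-1-yl trifluoromethanesulfonate (racemic), via lithium 4-methyl-4-vinylcyclobut-1-en-1-olate 6 (not isolated)
Conditions: LiN(iPr)2, THF, −78 °C; PhNTf2, −78 °C to 0 °C
Reagents that add atoms: N-phenylbis(trifluoromethanesulfonimide), O=S(=O)(N(c1ccccc1)S(=O)(=O)C(F)(F)F)C(F)(F)F
Why: The ketone can be enolised only towards its CH2 group because the other α-carbon is quaternary, and the lithium enolate is O-sulfonylated by the triflimide (enol triflate formation).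

Step 4
Reactants: 7 4-methyl-4-vinylcyclobut-1-en-1-yl trifluoromethanesulfonate
Product: 8 N-methoxy-N,4-dimethyl-4-vinylcyclobut-1-ene-1-carboxamide (racemic)
Conditions: Pd(OAc)2 (5 mol %), PPh3 (10 mol %), CO (1 atm), MeNH(OMe)·HCl, Et3N, DMF, rt to 40 °C
Reagents that add atoms: carbon monoxide, [C-]#[O+]; N,O-dimethylhydroxylamine hydrochloride, CNOC.Cl
Why: Zerovalent palladium inserts into the alkenyl C–O bond, CO insertion gives an acyl palladium species and the hydroxylamine traps it (palladium-catalysed aminocarbonylation of an enol triflate), while the isolated vinyl group is inert.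

Step 5
Reactants: 9 4-bromoresorcinol (4-bromobenzene-1,3-diol)
Product: 10 1-bromo-2,4-bis(methoxymethoxy)benzene
Conditions: MOMCl, iPr2NEt, CH2Cl2, 0 °C to rt
Reagents that add atoms: chloromethyl methyl ether, COCCl
Why: Both phenols are alkylated by the chloromethyl ether in the presence of the amine base (Williamson-type formation of the acetal ethers).

Step 6
Reactants: 10 1-bromo-2,4-bis(methoxymethoxy)benzene
Product: 13 [2,4-bis(methoxymethoxy)phenyl]boronic acid, via [2,4-bis(methoxymethoxy)phenyl]lithium 11 (not isolated), via lithium triisopropoxy[2,4-bis(methoxymethoxy)phenyl]borate 12 (not isolated)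
Conditions: n-BuLi, THF, −78 °C; B(OiPr)3, −78 °C to rt; H2O, pH 6 work-up
Reagents that add atoms: triisopropyl borate, CC(C)OB(OC(C)C)OC(C)C; water, O
Why: Bromine–lithium exchange at low temperature is faster than ring deprotonation, and the aryllithium is trapped by the borate and hydrolysed under near-neutral conditions that keep the acetals (lithiation–borylation).

Step 7
Reactants: 8 N-methoxy-N,4-dimethyl-4-vinylcyclobut-1-ene-1-carboxamide; 13 [2,4-bis(methoxymethoxy)phenyl]boronic acid
Product: 14 (1S,2RS,4R)-4-[2,4-bis(methoxymethoxy)phenyl]-N-methoxy-N,2-dimethyl-2-vinylcyclobutane-1-carboxamide (aryl trans to the amide; two epimers at the quaternary carbon)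
Conditions: [RhCl(C2H4)2]2 (2.5 mol %), 2,5-diphenylbicyclo[2.2.2]octa-2,5-diene (5.5 mol %, enantiomer giving the (4R)-amide), KOH (0.3 equiv), dioxane/H2O 10:1, 40 °C
Reagents that add atoms: none
Why: Hayashi–Miyaura asymmetric 1,4-addition, in which the aryl rhodium species adds to the strained cyclobutene C=C on the enantioface selected by the chiral diene ligand and so sets the aryl-bearing carbon, while protonation and base equilibration of the α-carbon give the trans amide and the similar size of methyl and vinyl on the remote quaternary carbon should leave the catalyst in control for both enantiomers of 8.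

Step 8
Reactants: 15 resorcinol
Product: 16 1,3-bis(methoxymethoxy)benzene
Conditions: MOMCl, iPr2NEt, CH2Cl2, 0 °C to rt
Reagents that add atoms: chloromethyl methyl ether, COCCl
Why: Both phenols are alkylated by the chloromethyl ether in the presence of the amine base (Williamson-type formation of the acetal ethers).

Step 9
Reactants: 16 1,3-bis(methoxymethoxy)benzene; 17 prenyl bromide (1-bromo-3-methylbut-2-ene)
Product: 19 1,3-bis(methoxymethoxy)-2-(3-methylbut-2-en-1-yl)benzene, via [2,6-bis(methoxymethoxy)phenyl]lithium 18 (not isolated)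
Conditions: n-BuLi, THF, 0 °C; CuI (10 mol %), then 17, −78 °C to rt
Reagents that add atoms: none
Why: Directed ortho-metalation occurs at the position flanked by the two acetal oxygens, and the copper-mediated aryl anion attacks the primary carbon of the allylic bromide (SN2 alkylation) to install the 3-methylbut-2-enyl group.

Step 10
Reactants: 19 1,3-bis(methoxymethoxy)-2-(3-methylbut-2-en-1-yl)benzene; 14 (1S,2RS,4R)-4-[2,4-bis(methoxymethoxy)phenyl]-N-methoxy-N,2-dimethyl-2-vinylcyclobutane-1-carboxamide
Product: 21 [2,4-bis(methoxymethoxy)-3-(3-methylbut-2-en-1-yl)phenyl]{(1S,2RS,4R)-4-[2,4-bis(methoxymethoxy)phenyl]-2-methyl-2-vinylcyclobutyl}methanone (two epimers at the quaternary carbon), via [2,4-bis(methoxymethoxy)-3-(3-methylbut-2-en-1-yl)phenyl]lithium 20 (not isolated)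
Conditions: 19, n-BuLi, TMEDA, THF, 0 °C; then 14, −78 °C to 0 °C; H2O quench
Reagents that add atoms: none
Why: The acetal oxygens direct a second ortho-lithiation to the ring carbon next to one OCH2OCH3 group, and addition to the N-methoxy-N-methylamide gives a chelated tetrahedral intermediate that releases the ketone only on work-up, so that over-addition is avoided, the benzylic stereocentre is untouched and the α-centre stays trans.

Step 11
Reactants: 22 2',4'-dihydroxyacetophenone
Product: 23 1-(2,4-dihydroxy-3-iodophenyl)ethan-1-one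
Conditions: I2 (0.4 equiv), HIO3 (0.2 equiv), EtOH/H2O, 35 °C
Reagents that add atoms: iodine, II; iodic acid, OI(=O)=O
Why: Electrophilic aromatic iodination takes place at the position between the two hydroxyl groups, which is ortho to both donors, and HIO3 reoxidises the iodide so that all iodine is used.

Step 12
Reactants: 23 1-(2,4-dihydroxy-3-iodophenyl)ethan-1-one
Product: 24 1-[3-iodo-2,4-bis(methoxymethoxy)phenyl]ethan-1-one
Conditions: NaH (2.4 equiv), MOMCl, DMF, 0 °C to rt
Reagents that add atoms: chloromethyl methyl ether, COCCl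
Why: Both sodium phenoxides, including the hydrogen-bonded one next to the ketone, are alkylated by the chloromethyl ether (phenol protection as acetals).

Step 13
Reactants: 24 1-[3-iodo-2,4-bis(methoxymethoxy)phenyl]ethan-1-one; 25 4-(methoxymethoxy)benzaldehyde
Product: 26 (E)-1-[3-iodo-2,4-bis(methoxymethoxy)phenyl]-3-[4-(methoxymethoxy)phenyl]prop-2-en-1-one
Conditions: KOH, EtOH/H2O, rt
Reagents that add atoms: none
Why: Claisen–Schmidt condensation, in which the methyl ketone enolate adds to the non-enolisable aldehyde and the aldol dehydrates to the conjugated E enone.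

Step 14
Reactants: 21 [2,4-bis(methoxymethoxy)-3-(3-methylbut-2-en-1-yl)phenyl]{(1S,2RS,4R)-4-[2,4-bis(methoxymethoxy)phenyl]-2-methyl-2-vinylcyclobutyl}methanone; 26 (E)-1-[3-iodo-2,4-bis(methoxymethoxy)phenyl]-3-[4-(methoxymethoxy)phenyl]prop-2-en-1-one
Product: 27 [2,4-bis(methoxymethoxy)-3-(3-methylbut-2-en-1-yl)phenyl]{(1S,2RS,4R)-4-[2,4-bis(methoxymethoxy)phenyl]-2-[(E)-2-{2,6-bis(methoxymethoxy)-3-[(E)-3-[4-(methoxymethoxy)phenyl]prop-2-enoyl]phenyl}ethenyl]-2-methylcyclobutyl}methanone (two epimers at the quaternary carbon)
Conditions: Pd2(dba)3 (2.5 mol %), [HP(t-Bu)3]BF4 (10 mol %), Cy2NMe (1.5 equiv), dioxane, 40 °C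
Reagents that add atoms: none
Why: Mizoroki–Heck reaction, in which zerovalent palladium inserts into the C–I bond, the monosubstituted vinyl group inserts with the aryl group going to its terminal carbon and β-hydride elimination, possible only away from the quaternary carbon, gives the E styrene, while the 1,2-disubstituted enone and the trisubstituted alkene are much less reactive and no stereocentre is affected.

Step 15
Reactants: 27 the 2-aroyl-1-methyl-1-styrylcyclobutane from step 14 (both epimers)
Product: 28 [2,4-bis(methoxymethoxy)-3-(3-methylbut-2-en-1-yl)phenyl]{(1S,2S,6R)-2-{2,6-bis(methoxymethoxy)-3-[(E)-3-[4-(methoxymethoxy)phenyl]prop-2-enoyl]phenyl}-6-[2,4-bis(methoxymethoxy)phenyl]-4-methylcyclohex-3-en-1-yl}methanone (aroyl trans to both aryl groups)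
Conditions: Sc(OTf)3 (20 mol %), 2,6-di-tert-butylpyridine (40 mol %), 4 Å molecular sieves, CH2Cl2, −40 °C to 0 °C
Reagents that add atoms: none
Why: Proposed new method: Sc(OTf)3 is expected to bind the aryl ketone oxygen together with the neighbouring methoxymethoxy oxygen of 27 and so to weaken the strained ring bond between the ketone α-carbon and the quaternary methyl/styryl carbon (a donor–acceptor cyclobutane), which ionises to a scandium enolate and a tertiary allyl cation conjugated through the styryl unit with the 2,6-dioxygenated arene. The enolate carbon then bonds to the far, benzylic end of the allyl cation, so that the four-membered ring is enlarged by the two styryl carbons in a net 1,3-shift; this closure is 6-endo-trig at the allyl cation with the enolate C=C exocyclic, and return to the cyclobutane or O-alkylation to a dihydropyran is reversible whereas the strain-free cyclohexenyl ketone is the thermodynamic sink. The closest known reaction types are the acid-promoted rearrangement of the vinylcyclobutanes formed in cationic (2+2) cycloadditions of dienes to cyclohexenes, the Lewis acid opening of donor–acceptor cyclobutanes and the stepwise polar Diels–Alder reaction of Lewis acid-chelated 2'-oxygenated chalcones. The benzylic carbon bearing the 2,4-bis(methoxymethoxy)phenyl group is not involved and fixes the absolute configuration, while the ketone α-carbon (re-formed from the planar enolate) and the new allylic/benzylic carbon are set relative to it, because enolisation and re-ionisation are reversible under the Lewis acid, in favour of the trans,trans isomer with all three substituents pseudoequatorial; both quaternary-carbon epimers of 27 give the same ion pair. The step needs C–C bond formation at the remote allyl terminus in preference to fragmentation of the ion pair into chalcone and diene, which would erase the benzylic centre, and the tether between the two charged halves, the low temperature and the buffered non-nucleophilic medium are relied on to secure this and to spare the acetals.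

Step 16
Reactants: 28 the hepta(methoxymethyl) ether from step 15
Product: 29 [2,4-dihydroxy-3-(3-methylbut-2-en-1-yl)phenyl]{(1S,2S,6R)-2-{2,6-dihydroxy-3-[(E)-3-(4-hydroxyphenyl)prop-2-enoyl]phenyl}-6-(2,4-dihydroxyphenyl)-4-methylcyclohex-3-en-1-yl}methanone (CNP0283121.2)
Conditions: HCl (3 M aq), MeOH, 40 °C
Reagents that add atoms: none
Why: Acid-catalysed acetal exchange with methanol removes all seven methoxymethyl groups as dimethoxymethane without touching the three stereocentres, the ketone α-carbon being already in its more stable trans,trans arrangement.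

**Compound list**

1 | cyclopropyl phenyl sulfide | C1CC1Sc1ccccc1 | starting material
2 | methyl vinyl ketone | CC(=O)C=C | starting material
3 | 1-lithiocyclopropyl phenyl sulfide | [Li]C1(Sc2ccccc2)CC1 | intermediate (not isolated)
4 | 2-[1-(phenylsulfanyl)cyclopropyl]but-3-en-2-ol (racemic) | CC(O)(C=C)C1(Sc2ccccc2)CC1 | intermediate
5 | 2-methyl-2-vinylcyclobutan-1-one (racemic) | CC1(C=C)CCC1=O | intermediate
6 | lithium 4-methyl-4-vinylcyclobut-1-en-1-olate | [Li]OC1=CCC1(C)C=C | intermediate (not isolated)
7 | 4-methyl-4-vinylcyclobut-1-en-1-yl trifluoromethanesulfonate (racemic) | CC1(C=C)CC=C1OS(=O)(=O)C(F)(F)F | intermediate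
8 | N-methoxy-N,4-dimethyl-4-vinylcyclobut-1-ene-1-carboxamide (racemic) | CON(C)C(=O)C1=CCC1(C)C=C | intermediate
9 | 4-bromoresorcinol | Oc1ccc(Br)c(O)c1 | starting material
10 | 1-bromo-2,4-bis(methoxymethoxy)benzene | COCOc1ccc(Br)c(OCOC)c1 | intermediate
11 | [2,4-bis(methoxymethoxy)phenyl]lithium | [Li]c1ccc(OCOC)cc1OCOC | intermediate (not isolated)
12 | lithium triisopropoxy[2,4-bis(methoxymethoxy)phenyl]borate | [Li+].CC(C)O[B-](OC(C)C)(OC(C)C)c1ccc(OCOC)cc1OCOC | intermediate (not isolated)
13 | [2,4-bis(methoxymethoxy)phenyl]boronic acid | OB(O)c1ccc(OCOC)cc1OCOC | intermediate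
14 | (1S,2RS,4R)-4-[2,4-bis(methoxymethoxy)phenyl]-N-methoxy-N,2-dimethyl-2-vinylcyclobutane-1-carboxamide | CON(C)C(=O)[C@H]1[C@H](c2ccc(OCOC)cc2OCOC)CC1(C)C=C | intermediate
15 | resorcinol | Oc1cccc(O)c1 | starting material
16 | 1,3-bis(methoxymethoxy)benzene | COCOc1cccc(OCOC)c1 | intermediate
17 | prenyl bromide | CC(C)=CCBr | starting material
18 | [2,6-bis(methoxymethoxy)phenyl]lithium | [Li]c1c(OCOC)cccc1OCOC | intermediate (not isolated)
19 | 1,3-bis(methoxymethoxy)-2-(3-methylbut-2-en-1-yl)benzene | COCOc1cccc(OCOC)c1CC=C(C)C | intermediate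
20 | [2,4-bis(methoxymethoxy)-3-(3-methylbut-2-en-1-yl)phenyl]lithium | [Li]c1ccc(OCOC)c(CC=C(C)C)c1OCOC | intermediate (not isolated)
21 | [2,4-bis(methoxymethoxy)-3-(3-methylbut-2-en-1-yl)phenyl]{(1S,2RS,4R)-4-[2,4-bis(methoxymethoxy)phenyl]-2-methyl-2-vinylcyclobutyl}methanone | CC(C)=CCc1c(OCOC)ccc(C(=O)[C@H]2[C@H](c3ccc(OCOC)cc3OCOC)CC2(C)C=C)c1OCOC | intermediate
22 | 2',4'-dihydroxyacetophenone | CC(=O)c1ccc(O)cc1O | starting material
23 | 1-(2,4-dihydroxy-3-iodophenyl)ethan-1-one | CC(=O)c1ccc(O)c(I)c1O | intermediate
24 | 1-[3-iodo-2,4-bis(methoxymethoxy)phenyl]ethan-1-one | CC(=O)c1ccc(OCOC)c(I)c1OCOC | intermediate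
25 | 4-(methoxymethoxy)benzaldehyde | COCOc1ccc(C=O)cc1 | starting material
26 | (E)-1-[3-iodo-2,4-bis(methoxymethoxy)phenyl]-3-[4-(methoxymethoxy)phenyl]prop-2-en-1-one | COCOc1ccc(/C=C/C(=O)c2ccc(OCOC)c(I)c2OCOC)cc1 | intermediate
27 | [2,4-bis(methoxymethoxy)-3-(3-methylbut-2-en-1-yl)phenyl]{(1S,2RS,4R)-4-[2,4-bis(methoxymethoxy)phenyl]-2-[(E)-2-{2,6-bis(methoxymethoxy)-3-[(E)-3-[4-(methoxymethoxy)phenyl]prop-2-enoyl]phenyl}ethenyl]-2-methylcyclobutyl}methanone | CC(C)=CCc1c(OCOC)ccc(C(=O)[C@H]2[C@H](c3ccc(OCOC)cc3OCOC)CC2(C)/C=C/c2c(OCOC)ccc(C(=O)/C=C/c3ccc(OCOC)cc3)c2OCOC)c1OCOC | intermediate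
28 | [2,4-bis(methoxymethoxy)-3-(3-methylbut-2-en-1-yl)phenyl]{(1S,2S,6R)-2-{2,6-bis(methoxymethoxy)-3-[(E)-3-[4-(methoxymethoxy)phenyl]prop-2-enoyl]phenyl}-6-[2,4-bis(methoxymethoxy)phenyl]-4-methylcyclohex-3-en-1-yl}methanone | CC(C)=CCc1c(OCOC)ccc(C(=O)[C@@H]2[C@@H](c3c(OCOC)ccc(C(=O)/C=C/c4ccc(OCOC)cc4)c3OCOC)C=C(C)C[C@H]2c2ccc(OCOC)cc2OCOC)c1OCOC | intermediate
29 | [2,4-dihydroxy-3-(3-methylbut-2-en-1-yl)phenyl]{(1S,2S,6R)-2-{2,6-dihydroxy-3-[(E)-3-(4-hydroxyphenyl)prop-2-enoyl]phenyl}-6-(2,4-dihydroxyphenyl)-4-methylcyclohex-3-en-1-yl}methanone | CC(C)=CCc1c(O)ccc(C(=O)[C@@H]2[C@@H](c3c(O)ccc(C(=O)/C=C/c4ccc(O)cc4)c3O)C=C(C)C[C@H]2c2ccc(O)cc2O)c1O | target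

**Step count**

Total step count: 16. Longest linear sequence: 9 steps (steps 1, 2, 3, 4, 7, 10, 14, 15, 16).

**Three steps most likely to fail**

1. Step 15 (Proposed new method). The ion pair may fragment into chalcone and diene, which erases the benzylic centre before a non-selective recombination. The ring closure may show poor facial selectivity at the new allylic/benzylic carbon if equilibration is slow. The Lewis acid may also cleave acetals, after which a freed phenol could capture the cation.
Fallback (known chemistry, sets out from 19 and 26, returns at 29): the cyclohexene would be made by the chiral borate-catalysed Diels–Alder reaction of a 2'-hydroxychalcone with an aryl diene. Compound 19 would be lithiated as in step 10 and acylated with N-methoxy-N-methylacetamide to give 1-[2,4-bis(methoxymethoxy)-3-(3-methylbut-2-en-1-yl)phenyl]ethan-1-one F1. Claisen–Schmidt condensation with purchased 2,4-bis(methoxymethoxy)benzaldehyde (KOH, EtOH) would give (E)-1-[2,4-bis(methoxymethoxy)-3-(3-methylbut-2-en-1-yl)phenyl]-3-[2,4-bis(methoxymethoxy)phenyl]prop-2-en-1-one F2. Short exposure to dilute HCl in MeOH at 0 °C should remove the most labile acetal, the one ortho to the ketone, to give (E)-3-[2,4-bis(methoxymethoxy)phenyl]-1-[2-hydroxy-4-(methoxymethoxy)-3-(3-methylbut-2-en-1-yl)phenyl]prop-2-en-1-one F3. In parallel, Heck coupling of 26 with 2-methylbut-3-en-2-ol (Pd(OAc)2, P(o-tol)3, Et3N, DMF) would give (E)-1-{3-[(E)-3-hydroxy-3-methylbut-1-en-1-yl]-2,4-bis(methoxymethoxy)phenyl}-3-[4-(methoxymethoxy)phenyl]prop-2-en-1-one F4, and dehydration (MsCl, Et3N, CH2Cl2) would give the diene (E)-1-{2,4-bis(methoxymethoxy)-3-[(E)-3-methylbuta-1,3-dien-1-yl]phenyl}-3-[4-(methoxymethoxy)phenyl]prop-2-en-1-one F5. Cycloaddition of F3 and F5 with B(OPh)3 and (R)- or (S)-BINOL (THF, rt), followed by separation from the endo isomer, should give the exo adduct [2-hydroxy-4-(methoxymethoxy)-3-(3-methylbut-2-en-1-yl)phenyl]{(1S,2S,6R)-2-{2,6-bis(methoxymethoxy)-3-[(E)-3-[4-(methoxymethoxy)phenyl]prop-2-enoyl]phenyl}-6-[2,4-bis(methoxymethoxy)phenyl]-4-methylcyclohex-3-en-1-yl}methanone F6. Its six acetals would be removed under the conditions of step 16 to give 29.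

2. Step 7. Carbometalation of the amide-activated cyclobutene may be slow, so that protodeboronation of the electron-rich, ortho-substituted boronic acid takes over. Catalyst control over the two enantiomers of the racemic substrate may also be incomplete, which would erode the enantiopurity of the benzylic carbon.
Fallback (sets out from 8 and 19, returns at 21): the order of the two arylations is reversed so that the conjugate addition runs on a more electrophilic enone. The aryllithium generated from 19 as in step 10 would be added to 8 (THF, −78 °C) to give [2,4-bis(methoxymethoxy)-3-(3-methylbut-2-en-1-yl)phenyl](4-methyl-4-vinylcyclobut-1-en-1-yl)methanone F7. Rhodium-catalysed asymmetric 1,4-addition of 13 to F7 with the same chiral diene catalyst (in the enantiomer that leads to the 4R series), followed by base equilibration of the α-carbon, should give 21 directly.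

3. Step 14. Insertion of the vinyl group next to the quaternary carbon into the doubly ortho-substituted aryl palladium species may be slow. Arylation of the chalcone C=C may then compete, and prolonged heating may start the ring enlargement of the product before the controlled step.
Fallback (sets out from 21 and 24, returns at 27): the enone is taken out of the coupling and made afterwards. Heck coupling of 21 with the simpler iodide 24 under the conditions of step 14 would give [2,4-bis(methoxymethoxy)-3-(3-methylbut-2-en-1-yl)phenyl]{(1S,2RS,4R)-2-[(E)-2-[3-acetyl-2,6-bis(methoxymethoxy)phenyl]ethenyl]-4-[2,4-bis(methoxymethoxy)phenyl]-2-methylcyclobutyl}methanone F8. Claisen–Schmidt condensation of the acetyl group of F8 with 25 (KOH, EtOH, rt) should then give 27; the hindered cyclobutyl ketone has a single α-hydrogen and cannot give a condensation product.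

**Further compounds**

F1 | step 15 | 1-[2,4-bis(methoxymethoxy)-3-(3-methylbut-2-en-1-yl)phenyl]ethan-1-one | CC(=O)c1ccc(OCOC)c(CC=C(C)C)c1OCOC
F2 | step 15 | (E)-1-[2,4-bis(methoxymethoxy)-3-(3-methylbut-2-en-1-yl)phenyl]-3-[2,4-bis(methoxymethoxy)phenyl]prop-2-en-1-one | COCOc1ccc(/C=C/C(=O)c2ccc(OCOC)c(CC=C(C)C)c2OCOC)c(OCOC)c1
F3 | step 15 | (E)-3-[2,4-bis(methoxymethoxy)phenyl]-1-[2-hydroxy-4-(methoxymethoxy)-3-(3-methylbut-2-en-1-yl)phenyl]prop-2-en-1-one | COCOc1ccc(/C=C/C(=O)c2ccc(OCOC)c(CC=C(C)C)c2O)c(OCOC)c1
F4 | step 15 | (E)-1-{3-[(E)-3-hydroxy-3-methylbut-1-en-1-yl]-2,4-bis(methoxymethoxy)phenyl}-3-[4-(methoxymethoxy)phenyl]prop-2-en-1-one | COCOc1ccc(/C=C/C(=O)c2ccc(OCOC)c(/C=C/C(C)(C)O)c2OCOC)cc1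
F5 | step 15 | (E)-1-{2,4-bis(methoxymethoxy)-3-[(E)-3-methylbuta-1,3-dien-1-yl]phenyl}-3-[4-(methoxymethoxy)phenyl]prop-2-en-1-one | COCOc1ccc(/C=C/C(=O)c2ccc(OCOC)c(/C=C/C(C)=C)c2OCOC)cc1
F6 | step 15 | [2-hydroxy-4-(methoxymethoxy)-3-(3-methylbut-2-en-1-yl)phenyl]{(1S,2S,6R)-2-{2,6-bis(methoxymethoxy)-3-[(E)-3-[4-(methoxymethoxy)phenyl]prop-2-enoyl]phenyl}-6-[2,4-bis(methoxymethoxy)phenyl]-4-methylcyclohex-3-en-1-yl}methanone | CC(C)=CCc1c(OCOC)ccc(C(=O)[C@@H]2[C@@H](c3c(OCOC)ccc(C(=O)/C=C/c4ccc(OCOC)cc4)c3OCOC)C=C(C)C[C@H]2c2ccc(OCOC)cc2OCOC)c1O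
F7 | step 7 | [2,4-bis(methoxymethoxy)-3-(3-methylbut-2-en-1-yl)phenyl](4-methyl-4-vinylcyclobut-1-en-1-yl)methanone (racemic) | CC(C)=CCc1c(OCOC)ccc(C(=O)C2=CCC2(C)C=C)c1OCOC
F8 | step 14 | [2,4-bis(methoxymethoxy)-3-(3-methylbut-2-en-1-yl)phenyl]{(1S,2RS,4R)-2-[(E)-2-[3-acetyl-2,6-bis(methoxymethoxy)phenyl]ethenyl]-4-[2,4-bis(methoxymethoxy)phenyl]-2-methylcyclobutyl}methanone | CC(C)=CCc1c(OCOC)ccc(C(=O)[C@H]2[C@H](c3ccc(OCOC)cc3OCOC)CC2(C)/C=C/c2c(OCOC)ccc(C(C)=O)c2OCOC)c1OCOC
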